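**Plan**
1. Retrosynthetically, the two benzyl ethers on the outer naphthols are removed first, and ring A of the central naphthol is taken back by one dehydrogenation to a 2,4-diaryl-8-methoxy-1-tetralone.
2. In that ring, C1 (oxygenated, peri to the C8 methoxy group) and C4 (aryl-bearing) are both bonded to the anisole ring, at C8a and C4a. The C3–C4 bond is therefore cut and C4 is joined to C1 instead, giving a 2-aryl-1-(1-arylvinyl)benzocyclobutenol.
3. The carbinol is cut at the carbinol–alkenyl bond into a 2-arylbenzocyclobutenone and a 1-arylvinyllithium. The cyclobutenone is cut at both bonds to the arene into 3-methoxybenzyne and the ketene silyl acetal of an arylacetate.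
4. Forward: one aryl bromide (from naphthalene-1,8-diol) supplies both aryl units and 3-methoxyphenol supplies the aryne. The [2+2] closes the four-membered ring, the alkenyllithium is added, the ring expansion closes ring A, and dehydrogenation and debenzylation finish the synthesis.
5. The target has no stereocentre. The sp3 centres made on the way are racemic and are erased when ring A is aromatised.

Key step: step 15

Assumption: the target SMILES carries no stereodescriptor, so the two naphthyl–naphthyl axes are taken as not configurationally fixed and the target is treated as achiral.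

Ar below means 4-(benzyloxy)-5-methoxynaphthalen-1-yl.

**Route**

Step 1
Reactants: 1 3-methoxyphenol
Product: 2 1-methoxy-3-(methoxymethoxy)benzene
Conditions: MOMCl, iPr2NEt, CH2Cl2, 0 °C to rt
Reagents that add atoms: chloromethyl methyl ether, COCCl
Why: Base-mediated O-alkylation of the phenol (Williamson-type acetal ether formation) installs a methoxymethyl group that, together with the methoxy group, directs the coming lithiation to the carbon between the two oxygens.

Step 2
Reactants: 2 1-methoxy-3-(methoxymethoxy)benzene
Product: 4 2-iodo-1-methoxy-3-(methoxymethoxy)benzene, via aryllithium 3 (not isolated)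
Conditions: n-BuLi, THF, 0 °C to rt; then I2, THF, −78 °C to rt
Reagents that add atoms: iodine, II
Why: Directed ortho-metalation occurs at C2, the only position flanked and coordinated by both oxygen substituents, and iodine converts aryllithium 3 into the iodide by electrophilic iodination of the carbon–lithium bond.

Step 3
Reactants: 4 2-iodo-1-methoxy-3-(methoxymethoxy)benzene
Product: 5 2-iodo-3-methoxyphenol
Conditions: HCl (cat.), MeOH, 50 °C
Reagents that add atoms: none
Why: Acid-catalysed transacetalisation to methanol cleaves the methoxymethyl acetal, while the aryl methyl ether and the aryl iodide are inert to dilute acid.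

Step 4
Reactants: 5 2-iodo-3-methoxyphenol
Product: 6 2-iodo-3-methoxyphenyl trifluoromethanesulfonate
Conditions: Tf2O, pyridine, CH2Cl2, 0 °C
Reagents that add atoms: trifluoromethanesulfonic anhydride, O=S(=O)(OS(=O)(=O)C(F)(F)F)C(F)(F)F
Why: O-Sulfonylation of the phenol is routine and gives the ortho-iodoaryl triflate that eliminates to an aryne after iodine–lithium exchange.

Step 5
Reactants: 7 naphthalene-1,8-diol
Product: 8 8-methoxynaphthalen-1-ol
Conditions: MeI (1.1 equiv), K2CO3, acetone, reflux
Reagents that add atoms: iodomethane, CI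
Why: Williamson methylation stops at the monoether because the remaining hydroxyl group is locked in a peri hydrogen bond to the new methoxy oxygen and its phenoxide forms far less readily than the first.

Step 6
Reactants: 8 8-methoxynaphthalen-1-ol
Product: 9 4-bromo-8-methoxynaphthalen-1-ol
Conditions: NBS (1.0 equiv), MeCN, −20 to 0 °C, dark
Reagents that add atoms: N-bromosuccinimide, O=C1CCC(=O)N1Br
Why: Electrophilic aromatic bromination takes place in the ring carrying the free hydroxyl group, the strongest donor (the methoxy lone pair being engaged in the peri hydrogen bond), and in acetonitrile without an amine additive 1-naphthols are brominated para to oxygen, here at C4.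

Step 7
Reactants: 9 4-bromo-8-methoxynaphthalen-1-ol; 10 benzyl bromide
Product: 11 4-(benzyloxy)-1-bromo-5-methoxynaphthalene
Conditions: K2CO3, DMF, 60 °C
Reagents that add atoms: benzyl bromide (compound 10), BrCc1ccccc1
Why: Williamson benzylation of the potassium naphthoxide in a dipolar aprotic solvent overcomes the peri hydrogen bond and protects the oxygen as an ether stable to organolithium reagents, amide bases, fluoride and peracid.

Step 8
Reactants: 11 4-(benzyloxy)-1-bromo-5-methoxynaphthalene
Product: 12 ethyl 2-[4-(benzyloxy)-5-methoxynaphthalen-1-yl]acetate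
Conditions: BrZnCH2CO2Et (commercial solution), Pd2(dba)3 (cat.), XPhos (cat.), THF, 60 °C
Reagents that add atoms: (2-ethoxy-2-oxoethyl)zinc bromide, CCOC(=O)C[Zn]Br
Why: Negishi-type cross-coupling of the Reformatsky reagent at zerovalent palladium, supported by a bulky biarylphosphine that promotes oxidative addition to the electron-rich hindered bromide, forms the aryl–CH2 bond without touching the benzyl ether.

Step 9
Reactants: 12 ethyl 2-[4-(benzyloxy)-5-methoxynaphthalen-1-yl]acetate
Product: 14 tert-butyl({2-[4-(benzyloxy)-5-methoxynaphthalen-1-yl]-1-ethoxyethenyl}oxy)dimethylsilane (E/Z mixture; used crude), via lithium enolate 13 (not isolated)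
Conditions: LiN(iPr)2, THF, −78 °C; then TBSCl, DMPU, −78 °C to rt; non-aqueous work-up
Reagents that add atoms: tert-butyldimethylsilyl chloride, CC(C)(C)[Si](C)(C)Cl
Why: Kinetic deprotonation of the ester gives lithium enolate 13, which is silylated on oxygen in the presence of DMPU (ester enolate O-silylation) to the ketene silyl acetal, whose double-bond geometry does not matter for the cycloaddition.

Step 10
Reactants: 11 4-(benzyloxy)-1-bromo-5-methoxynaphthalene
Product: 16 1-[4-(benzyloxy)-5-methoxynaphthalen-1-yl]ethan-1-one, via aryllithium 15 (not isolated)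
Conditions: n-BuLi, THF, −78 °C; then MeC(O)N(OMe)Me, −78 to 0 °C; then 1 M HCl
Reagents that add atoms: N-methoxy-N-methylacetamide, CON(C)C(C)=O
Why: Bromine–lithium exchange gives aryllithium 15, and its acylation by the N-methoxy-N-methylamide stops at the ketone because the chelated tetrahedral adduct survives until the acidic quench (Weinreb ketone synthesis).

Step 11
Reactants: 16 1-[4-(benzyloxy)-5-methoxynaphthalen-1-yl]ethan-1-one
Product: 17 N'-{1-[4-(benzyloxy)-5-methoxynaphthalen-1-yl]ethylidene}-2,4,6-tri(propan-2-yl)benzenesulfonohydrazide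
Conditions: 2,4,6-triisopropylbenzenesulfonohydrazide, HCl (cat.), MeOH/THF, rt
Reagents that add atoms: 2,4,6-tri(propan-2-yl)benzenesulfonohydrazide, NNS(=O)(=O)c1c(C(C)C)cc(C(C)C)cc1C(C)C
Why: Acid-catalysed condensation of the methyl ketone with the sulfonylhydrazide gives the hydrazone, the triisopropylphenyl group being chosen because it suppresses ortho-lithiation of the sulfonyl arene in the following Shapiro reaction.

Step 12
Reactants: 6 2-iodo-3-methoxyphenyl trifluoromethanesulfonate; 14 ketene silyl acetal (2 equiv)
Product: 20 tert-butyl({8-[4-(benzyloxy)-5-methoxynaphthalen-1-yl]-7-ethoxy-5-methoxybicyclo[4.2.0]octa-1,3,5-trien-7-yl}oxy)dimethylsilane (racemic diastereomer mixture), via aryllithium 18 (not isolated), via 3-methoxybenzyne 19 (not isolated)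
Conditions: n-BuLi (1.1 equiv), THF, −78 °C
Reagents that add atoms: none
Why: Iodine–lithium exchange gives aryllithium 18, which loses lithium triflate to 3-methoxybenzyne 19, and the stepwise polar [2+2] cycloaddition is regioselective because the nucleophilic benzylic carbon of 14 attacks the aryne carbon meta to the methoxy group, so that the developing aryl anion sits next to the inductively withdrawing oxygen and closes on the oxocarbenium carbon; the two new stereocentres form without control as a racemic mixture and one disappears in step 13.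

Step 13
Reactants: 20 benzocyclobutenone ethyl silyl acetal
Product: 21 8-[4-(benzyloxy)-5-methoxynaphthalen-1-yl]-5-methoxybicyclo[4.2.0]octa-1,3,5-trien-7-one (racemic)
Conditions: aq. HF, MeCN, 0 °C to rt
Reagents that add atoms: none
Why: Fluoride removes the silyl group of the mixed acetal and the resulting hemiacetal collapses to the strained ketone (acetal hydrolysis), conditions under which benzyl and methyl aryl ethers are stable.

Step 14
Reactants: 17 trisylhydrazone (1.3 equiv); 21 2-arylbenzocyclobutenone
Product: 23 8-[4-(benzyloxy)-5-methoxynaphthalen-1-yl]-7-{1-[4-(benzyloxy)-5-methoxynaphthalen-1-yl]ethenyl}-5-methoxybicyclo[4.2.0]octa-1,3,5-trien-7-ol (racemic; either diastereomer), via alkenyllithium 22 (not isolated)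
Conditions: n-BuLi (2 equiv per 17), THF, −78 to 0 °C; then 21, −78 °C; then aq. NH4Cl, −78 °C
Reagents that add atoms: none
Why: In a Shapiro reaction two equivalents of butyllithium convert the hydrazone, with loss of sulfinate and dinitrogen, into alkenyllithium 22, which adds 1,2 to the strained ketone from the face opposite the C8 aryl group (enolisation is disfavoured because it would create a benzocyclobutadiene), the carbinol configuration being irrelevant since either diastereomer undergoes the ring expansion.

Step 15
Reactants: 23 1-(1-arylvinyl)-2-arylbenzocyclobutenol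
Product: 27 2,4-bis[4-(benzyloxy)-5-methoxynaphthalen-1-yl]-8-methoxy-3,4-dihydronaphthalen-1(2H)-one (racemic cis/trans mixture), via potassium alkoxide 24 (not isolated), via ring-opened dienolate 25 (not isolated), via potassium enolate 26 (not isolated)
Conditions: KN(SiMe3)2 (1.1 equiv), THF, −78 to 0 °C; then 1 M HCl, 0 °C
Reagents that add atoms: none
Why: Deprotonation gives potassium alkoxide 24, whose oxyanion accelerates cleavage of the strained C7–C8 σ bond (C1–C4 of the future tetralone), the oxygen rotating outward and the alkenyl group inward, to the o-quinodimethane dienolate 25, which is equally a diarylmethyl anion conjugated to an α-aryl enone. Ring A then closes by bonding of C8 (tetralone C4) to the alkenyl CH2 (C3), either as a thermally allowed disrotatory 6π electrocyclisation of the triene CH2=C(Ar)–C(O−)=C8a–C4a=CHAr or, in the stepwise description, as a 6-endo-trig conjugate addition; both give enolate 26 and restore the benzene ring. The closest known reaction type is the alkoxide-accelerated ring expansion of 1-alkenylbenzocyclobutenols to 1-tetralones. The stereocentre at C4 arises in the closure and that at C2 on protonation of 26; neither is controlled nor needs to be, because both are removed in steps 16 and 17, and for the same reason either diastereomer of 23 serves. The selectivity required is cleavage of the C7–C8 bond and not of the C7–arene bond, which is secured by the diarylmethyl-stabilised anion that the C8 naphthyl group provides and by the strong outward preference of the oxyanion; once the ring is open, the six-membered ring through C3–C4 is the only closure other than return to 23.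

Step 16
Reactants: 27 2,4-diaryl-8-methoxytetralone
Product: 29 2,4-bis[4-(benzyloxy)-5-methoxynaphthalen-1-yl]-8-methoxy-2-(phenylselanyl)-3,4-dihydronaphthalen-1(2H)-one (racemic diastereomer mixture), via lithium enolate 28 (not isolated)
Conditions: LiN(iPr)2 (1.1 equiv), THF, −78 °C; then PhSeBr, −78 °C
Reagents that add atoms: benzeneselenenyl bromide, Br[Se]c1ccccc1
Why: Kinetic deprotonation of the isolated tetralone at C2, the only α-position, by the lithium amide gives lithium enolate 28, which is selenenylated at carbon (enolate α-selenenylation); the new quaternary stereocentre forms without control and is removed in step 17.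

Step 17
Reactants: 29 α-phenylselanyl tetralone
Product: 32 2,4-bis[4-(benzyloxy)-5-methoxynaphthalen-1-yl]-8-methoxynaphthalen-1-ol, via selenoxide 30 (not isolated), via dienone tautomer 31 (not isolated)
Conditions: mCPBA (1.05 equiv), CH2Cl2, −78 °C; then pyridine, −78 °C to rt
Reagents that add atoms: none
Why: Chemoselective oxidation of selenium at low temperature gives selenoxide 30, whose syn-elimination towards C3 (selenoxide elimination) gives the cross-conjugated ketone 31, which tautomerises through its doubly benzylic C4–H to the aromatic naphthol, pyridine buffering the acids formed.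

Step 18
Reactants: 32 dibenzyl-protected trinaphthyl
Product: 33 2,4-bis(4-hydroxy-5-methoxynaphthalen-1-yl)-8-methoxynaphthalen-1-ol (CNP0528831.0)
Conditions: H2 (1 atm), Pd/C, EtOAc/MeOH, rt
Reagents that add atoms: none
Why: Hydrogenolysis of the two benzyl aryl ethers over palladium on carbon frees the outer naphthols, while the methyl ethers and the naphthalene rings are untouched at atmospheric pressure.

**Compound list**

1 | 3-methoxyphenol | COc1cccc(O)c1 | starting material
2 | 1-methoxy-3-(methoxymethoxy)benzene | COCOc1cccc(OC)c1 | intermediate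
3 | [2-methoxy-6-(methoxymethoxy)phenyl]lithium (formed in situ) | [Li]c1c(OC)cccc1OCOC | intermediate
4 | 2-iodo-1-methoxy-3-(methoxymethoxy)benzene | COCOc1cccc(OC)c1I | intermediate
5 | 2-iodo-3-methoxyphenol | COc1cccc(O)c1I | intermediate
6 | 2-iodo-3-methoxyphenyl trifluoromethanesulfonate | COc1cccc(OS(=O)(=O)C(F)(F)F)c1I | intermediate
7 | naphthalene-1,8-diol | Oc1cccc2cccc(O)c12 | starting material
8 | 8-methoxynaphthalen-1-ol | COc1cccc2cccc(O)c12 | intermediate
9 | 4-bromo-8-methoxynaphthalen-1-ol | COc1cccc2c(Br)ccc(O)c12 | intermediate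
10 | benzyl bromide | BrCc1ccccc1 | starting material
11 | 4-(benzyloxy)-1-bromo-5-methoxynaphthalene | COc1cccc2c(Br)ccc(OCc3ccccc3)c12 | intermediate
12 | ethyl 2-[4-(benzyloxy)-5-methoxynaphthalen-1-yl]acetate | CCOC(=O)Cc1ccc(OCc2ccccc2)c2c(OC)cccc12 | intermediate
13 | lithium enolate of ester 12 (formed in situ) | CCOC(O[Li])=Cc1ccc(OCc2ccccc2)c2c(OC)cccc12 | intermediate
14 | tert-butyl({2-[4-(benzyloxy)-5-methoxynaphthalen-1-yl]-1-ethoxyethenyl}oxy)dimethylsilane (E/Z mixture) | CCOC(O[Si](C)(C)C(C)(C)C)=Cc1ccc(OCc2ccccc2)c2c(OC)cccc12 | intermediate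
15 | [4-(benzyloxy)-5-methoxynaphthalen-1-yl]lithium (formed in situ) | [Li]c1ccc(OCc2ccccc2)c2c(OC)cccc12 | intermediate
16 | 1-[4-(benzyloxy)-5-methoxynaphthalen-1-yl]ethan-1-one | CC(=O)c1ccc(OCc2ccccc2)c2c(OC)cccc12 | intermediate
17 | N'-{1-[4-(benzyloxy)-5-methoxynaphthalen-1-yl]ethylidene}-2,4,6-tri(propan-2-yl)benzenesulfonohydrazide | CC(=NNS(=O)(=O)c1c(C(C)C)cc(C(C)C)cc1C(C)C)c1ccc(OCc2ccccc2)c2c(OC)cccc12 | intermediate
18 | 2-lithio-3-methoxyphenyl trifluoromethanesulfonate (formed in situ) | [Li]c1c(OC)cccc1OS(=O)(=O)C(F)(F)F | intermediate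
19 | 3-methoxybenzyne (formed in situ) | COC1=CC=CC#C1 | intermediate
20 | tert-butyl({8-[4-(benzyloxy)-5-methoxynaphthalen-1-yl]-7-ethoxy-5-methoxybicyclo[4.2.0]octa-1,3,5-trien-7-yl}oxy)dimethylsilane (racemic diastereomer mixture) | CCOC1(O[Si](C)(C)C(C)(C)C)C(c2ccc(OCc3ccccc3)c3c(OC)cccc23)c2cccc(OC)c21 | intermediate
21 | 8-[4-(benzyloxy)-5-methoxynaphthalen-1-yl]-5-methoxybicyclo[4.2.0]octa-1,3,5-trien-7-one (racemic) | COc1cccc2C(c3ccc(OCc4ccccc4)c4c(OC)cccc34)C(=O)c12 | intermediate
22 | {1-[4-(benzyloxy)-5-methoxynaphthalen-1-yl]ethenyl}lithium (formed in situ) | [Li]C(=C)c1ccc(OCc2ccccc2)c2c(OC)cccc12 | intermediate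
23 | 8-[4-(benzyloxy)-5-methoxynaphthalen-1-yl]-7-{1-[4-(benzyloxy)-5-methoxynaphthalen-1-yl]ethenyl}-5-methoxybicyclo[4.2.0]octa-1,3,5-trien-7-ol (racemic; either diastereomer) | COc1cccc2C(c3ccc(OCc4ccccc4)c4c(OC)cccc34)C(O)(C(=C)c3ccc(OCc4ccccc4)c4c(OC)cccc34)c12 | intermediate
24 | potassium alkoxide of 23 (formed in situ) | COc1cccc2C(c3ccc(OCc4ccccc4)c4c(OC)cccc34)C([O-])(C(=C)c3ccc(OCc4ccccc4)c4c(OC)cccc34)c12.[K+] | intermediate
25 | ring-opened o-quinodimethane dienolate, potassium salt (formed in situ) | COC1=CC=CC(=Cc2ccc(OCc3ccccc3)c3c(OC)cccc23)C1=C([O-])C(=C)c1ccc(OCc2ccccc2)c2c(OC)cccc12.[K+] | intermediate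
26 | potassium enolate of tetralone 27 (formed in situ) | COc1cccc2C(c3ccc(OCc4ccccc4)c4c(OC)cccc34)CC(c3ccc(OCc4ccccc4)c4c(OC)cccc34)=C([O-])c12.[K+] | intermediate
27 | 2,4-bis[4-(benzyloxy)-5-methoxynaphthalen-1-yl]-8-methoxy-3,4-dihydronaphthalen-1(2H)-one (racemic cis/trans mixture) | COc1cccc2C(c3ccc(OCc4ccccc4)c4c(OC)cccc34)CC(c3ccc(OCc4ccccc4)c4c(OC)cccc34)C(=O)c12 | intermediate
28 | lithium enolate of tetralone 27 (formed in situ) | COc1cccc2C(c3ccc(OCc4ccccc4)c4c(OC)cccc34)CC(c3ccc(OCc4ccccc4)c4c(OC)cccc34)=C(O[Li])c12 | intermediate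
29 | 2,4-bis[4-(benzyloxy)-5-methoxynaphthalen-1-yl]-8-methoxy-2-(phenylselanyl)-3,4-dihydronaphthalen-1(2H)-one (racemic diastereomer mixture) | COc1cccc2C(c3ccc(OCc4ccccc4)c4c(OC)cccc34)CC(c3ccc(OCc4ccccc4)c4c(OC)cccc34)([Se]c3ccccc3)C(=O)c12 | intermediate
30 | selenoxide of 29 (formed in situ) | COc1cccc2C(c3ccc(OCc4ccccc4)c4c(OC)cccc34)CC(c3ccc(OCc4ccccc4)c4c(OC)cccc34)([Se](=O)c3ccccc3)C(=O)c12 | intermediate
31 | 2,4-bis[4-(benzyloxy)-5-methoxynaphthalen-1-yl]-8-methoxynaphthalen-1(4H)-one (racemic; formed in situ) | COc1cccc2C(c3ccc(OCc4ccccc4)c4c(OC)cccc34)C=C(c3ccc(OCc4ccccc4)c4c(OC)cccc34)C(=O)c12 | intermediate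
32 | 2,4-bis[4-(benzyloxy)-5-methoxynaphthalen-1-yl]-8-methoxynaphthalen-1-ol | COc1cccc2c(-c3ccc(OCc4ccccc4)c4c(OC)cccc34)cc(-c3ccc(OCc4ccccc4)c4c(OC)cccc34)c(O)c12 | intermediate
33 | 2,4-bis(4-hydroxy-5-methoxynaphthalen-1-yl)-8-methoxynaphthalen-1-ol (CNP0528831.0) | COc1cccc2c(-c3cc(-c4ccc(O)c5c(OC)cccc45)c4cccc(OC)c4c3O)ccc(O)c12 | target

**Step count**

Total: 18 steps. Longest linear sequence: 12 steps (5, 6, 7, 8, 9, 12, 13, 14, 15, 16, 17, 18). Bromide 11 feeds both aryl branches (steps 8 and 10).

**Steps most likely to fail and their fallbacks**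

Step 15 (ring expansion). The potassium alkoxide may fragment along the carbinol–arene bond instead of the C7–C8 bond, or the ring-opened anion may be protonated or add intermolecularly before it closes in this crowded system. The fallback runs the same bond reorganisation without any anion. Carbinol 23 would be silylated (Me3SiOTf, 2,6-lutidine, CH2Cl2, −78 °C) to the trimethylsilyl ether F1. Heating F1 in toluene at 110 °C should bring about thermal conrotatory opening with the siloxy group outward and 6π closure to the silyl enol ether F2. Dilute HCl in THF then returns the route to tetralone 27.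

Step 12 (aryne [2+2]). The hindered, aryl-conjugated ketene acetal may add too slowly, so that the aryne is consumed by butyllithium, or the aryl anion formed after the first C–C bond may pick up the acidic benzylic hydrogen instead of closing the four-membered ring. The fallback introduces the C4 aryl group after the ring expansion. Triflate 6 and the commercial, unhindered tert-butyl[(1-methoxyethenyl)oxy]dimethylsilane (n-BuLi, THF, −78 °C) should give the mixed acetal F3, and aqueous HF in MeCN then gives 5-methoxybenzocyclobutenone F4. Alkenyllithium 22 (from 17 as in step 14) adds to F4 to give the carbinol F5. Treatment of F5 with KN(SiMe3)2 (THF, −78 to 0 °C) and then PhSeBr in the same flask should give the selenide F6, which mCPBA and pyridine convert into the 2-aryl-8-methoxynaphthalen-1-ol F7. NBS in MeCN brominates F7 para to the hydroxyl group to give the 4-bromonaphthol F8. Suzuki–Miyaura coupling of F8 (Pd(PPh3)4, K3PO4, dioxane/water, 80 °C) with the pinacol boronate F9, made from bromide 11 with B2pin2, Pd(dppf)Cl2 and KOAc, rejoins the route at naphthol 32.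

Step 14 (Shapiro reaction and addition). Alkenyllithium formation may be incomplete, excess butyllithium may metalate the benzylic OCH2 group, and the bulky alkenyllithium may add too slowly to a carbonyl group shielded by the neighbouring naphthyl group, so that the ketone is recovered or ring-opened. The fallback adds a small nucleophile and builds the 1-arylvinyl unit afterwards. Ketone 21 and ethynylmagnesium bromide (THF, −78 to 0 °C) should give the ethynyl carbinol F10. Hydrostannation with Bu3SnH and catalytic Mo(CO)3(CNtBu)3 (THF, 55 °C), which places tin on the internal carbon of propargylic alcohols, gives the alkenylstannane F11. Stille coupling of F11 with bromide 11 (Pd(PPh3)4, CuCl, LiCl, DMSO, 50 °C) returns the route to carbinol 23.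

**Further compounds**

F1 | step 15 | ({8-[4-(benzyloxy)-5-methoxynaphthalen-1-yl]-7-{1-[4-(benzyloxy)-5-methoxynaphthalen-1-yl]ethenyl}-5-methoxybicyclo[4.2.0]octa-1,3,5-trien-7-yl}oxy)trimethylsilane (racemic) | COc1cccc2C(c3ccc(OCc4ccccc4)c4c(OC)cccc34)C(O[Si](C)(C)C)(C(=C)c3ccc(OCc4ccccc4)c4c(OC)cccc34)c12
F2 | step 15 | {[2,4-bis(4-(benzyloxy)-5-methoxynaphthalen-1-yl)-8-methoxy-3,4-dihydronaphthalen-1-yl]oxy}trimethylsilane (racemic) | COc1cccc2C(c3ccc(OCc4ccccc4)c4c(OC)cccc34)CC(c3ccc(OCc4ccccc4)c4c(OC)cccc34)=C(O[Si](C)(C)C)c12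
F3 | step 12 | tert-butyl[(5,7-dimethoxybicyclo[4.2.0]octa-1,3,5-trien-7-yl)oxy]dimethylsilane (racemic) | COC1(O[Si](C)(C)C(C)(C)C)Cc2cccc(OC)c21
F4 | step 12 | 5-methoxybicyclo[4.2.0]octa-1,3,5-trien-7-one | COc1cccc2CC(=O)c12
F5 | step 12 | 7-{1-[4-(benzyloxy)-5-methoxynaphthalen-1-yl]ethenyl}-5-methoxybicyclo[4.2.0]octa-1,3,5-trien-7-ol (racemic) | COc1cccc2CC(O)(C(=C)c3ccc(OCc4ccccc4)c4c(OC)cccc34)c12
F6 | step 12 | 2-[4-(benzyloxy)-5-methoxynaphthalen-1-yl]-8-methoxy-2-(phenylselanyl)-3,4-dihydronaphthalen-1(2H)-one (racemic) | COc1cccc2CCC(c3ccc(OCc4ccccc4)c4c(OC)cccc34)([Se]c3ccccc3)C(=O)c12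
F7 | step 12 | 2-[4-(benzyloxy)-5-methoxynaphthalen-1-yl]-8-methoxynaphthalen-1-ol | COc1cccc2ccc(-c3ccc(OCc4ccccc4)c4c(OC)cccc34)c(O)c12
F8 | step 12 | 2-[4-(benzyloxy)-5-methoxynaphthalen-1-yl]-4-bromo-8-methoxynaphthalen-1-ol | COc1cccc2c(Br)cc(-c3ccc(OCc4ccccc4)c4c(OC)cccc34)c(O)c12
F9 | step 12 | 2-[4-(benzyloxy)-5-methoxynaphthalen-1-yl]-4,4,5,5-tetramethyl-1,3,2-dioxaborolane | COc1cccc2c(B3OC(C)(C)C(C)(C)O3)ccc(OCc3ccccc3)c12
F10 | step 14 | 8-[4-(benzyloxy)-5-methoxynaphthalen-1-yl]-7-ethynyl-5-methoxybicyclo[4.2.0]octa-1,3,5-trien-7-ol (racemic) | COc1cccc2C(c3ccc(OCc4ccccc4)c4c(OC)cccc34)C(O)(C#C)c12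
F11 | step 14 | 8-[4-(benzyloxy)-5-methoxynaphthalen-1-yl]-5-methoxy-7-[1-(tributylstannyl)ethenyl]bicyclo[4.2.0]octa-1,3,5-trien-7-ol (racemic) | COc1cccc2C(c3ccc(OCc4ccccc4)c4c(OC)cccc34)C(O)(C(=C)[Sn](CCCC)(CCCC)CCCC)c12
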